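## Retrosynthetic overview

1. Target 24 comes from silyl peroxide 23 by desilylation; the E-enone of 23 comes from β-acetoxy ketone 22 by loss of AcOH; the C11 peroxide comes from cobalt-catalysed O2/Et3SiH peroxidation of the isopropenyl group of 21.
2. The C9–C10 bond is made by an intermolecular aldol addition of the lithium enolate of epoxy methyl ketone 15 to methacrolein 16.
3. Ketone 15 comes from epoxy aldehyde 13 (MeMgBr, then oxidation); 13 comes from Sharpless epoxidation of allylic alcohol 11 (sets C7), itself made by allylic chlorination of the isopropenyl group.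
4. C5 comes from (R)-carvone 1; C6–O is set by enolate hydroxylation (trans); C1 reduction and hydroxyl-directed epoxidation give the cis C2/C3 oxirane; C1 is re-oxidised after the aldol.
5. Ring order: carbocycle from the chiral pool, then the ring oxirane (step 5), then the side-chain oxirane (step 8).

Convention: carvone locants are kept throughout (ring C1 = carbonyl carbon, C2 = CMe, C5 = carbon carrying the side chain, C6 between C1 and C5; side chain C7 on C5, then C8–C11, and C14 = CH2 on C7); β is the ring face of the C5 side chain, α the other face.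

## Route

Step 1
Reactants: 1 (R)-(−)-carvone
Product: 3 (5S,6S)-6-hydroxycarvone, via lithium dienolate 2 (not isolated)
Conditions: LiN(iPr)2, THF, −78 °C; then 2-(phenylsulfonyl)-3-phenyloxaziridine, −78 °C; aq. NH4Cl
Reagents that add atoms: 2-(phenylsulfonyl)-3-phenyloxaziridine, O=S(=O)(N1OC1c1ccccc1)c1ccccc1 (O at C6); lithium diisopropylamide, [Li]N(C(C)C)C(C)C (Li of 2 only)
Why: Kinetic deprotonation at C6 gives the cross-conjugated dienolate, which is hydroxylated (Davis enolate oxidation) anti to the C5 isopropenyl group to give the trans (6α) alcohol, also the more stable diequatorial epimer.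

Step 2
Reactants: 3 (5S,6S)-6-hydroxycarvone + 4 3-methylbutanoyl chloride
Product: 5 trans-6-(3-methylbutanoyloxy)carvone
Conditions: pyridine, DMAP (cat.), CH2Cl2, 0 °C
Reagents that add atoms: none
Why: DMAP-catalysed O-acylation of the secondary α-ketol installs the target's ester early, where it also serves as the C6–O protecting group, without touching a stereocentre.

Step 3
Reactants: 5 trans-6-(3-methylbutanoyloxy)carvone
Product: 6 allylic chloride (C5 substituent 3-chloroprop-1-en-2-yl)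
Conditions: Ca(OCl)2, CO2 (dry ice), CH2Cl2/H2O, 0 °C
Reagents that add atoms: calcium hypochlorite, [Ca+2].[O-]Cl.[O-]Cl (Cl, delivered as HOCl)
Why: Ene-type allylic chlorination by HOCl made in situ attacks only the electron-rich 1,1-disubstituted alkene (the enone alkene is electron-poor) and shifts the double bond to give the 2-(chloromethyl)vinyl group.

Step 4
Reactants: 6 allylic chloride
Product: 7 cyclohexenol (1β-OH)
Conditions: NaBH4, CeCl3·7H2O, MeOH, −78 °C
Reagents that add atoms: none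
Why: Luche reduction gives clean 1,2-reduction, and axial hydride delivery gives the equatorial 1β-alcohol (cis to the C5 side chain, trans to the C6 ester), as in the reduction of carvone to cis-carveol.

Step 5
Reactants: 7 cyclohexenol
Product: 8 ring epoxy alcohol (2β,3β-oxirane)
Conditions: VO(acac)2 (cat.), t-BuOOH, CH2Cl2, 0 °C → rt
Reagents that add atoms: tert-butyl hydroperoxide, CC(C)(C)OO
Why: Hydroxyl-directed vanadium-catalysed epoxidation delivers oxygen to the ring alkene on the face of the C1 hydroxyl, setting C2 and C3 as the β-oxirane, while the side-chain alkene (no directing OH, electron-poor) is untouched.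

Step 6
Reactants: 8 ring epoxy alcohol
Product: 9 C1 triethylsilyl ether
Conditions: Et3SiOTf, 2,6-lutidine, CH2Cl2, −78 °C
Reagents that add atoms: triethylsilyl trifluoromethanesulfonate, CC[Si](CC)(CC)OS(=O)(=O)C(F)(F)F
Why: Silylation with the silyl triflate and a hindered base protects the hindered C1 alcohol (the future ketone) without touching the allylic chloride, ester or oxirane.

Step 7
Reactants: 9 C1 triethylsilyl ether
Product: 11 allylic alcohol (C5 substituent 3-hydroxyprop-1-en-2-yl), via allylic formate 10 (not isolated)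
Conditions: HCO2Na, Bu4NI (cat.), DMF, 50 °C; then K2CO3 (cat.), MeOH, 0 °C
Reagents that add atoms: sodium formate, [Na+].[O-]C=O
Why: SN2 displacement of the primary allylic chloride by formate (SN2 and SN2' give the same product) and mild methanolysis of the very labile formate release the alcohol while the hindered secondary ester and the silyl ether survive.

Step 8
Reactants: 11 allylic alcohol
Product: 12 side-chain epoxy alcohol (C7 S)
Conditions: Ti(OiPr)4 (10 mol %), L-(+)-diethyl tartrate (12 mol %), t-BuOOH, 4 Å MS, CH2Cl2, −20 °C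
Reagents that add atoms: tert-butyl hydroperoxide, CC(C)(C)OO
Why: Sharpless asymmetric epoxidation of the 2-substituted allylic alcohol is reagent-controlled, and L-(+)-tartrate delivers oxygen to the face that gives the target's C7 configuration (the same sense as (S)-2-methylglycidol from methallyl alcohol).

Step 9
Reactants: 12 side-chain epoxy alcohol
Product: 13 epoxy aldehyde
Conditions: DMP, NaHCO3, CH2Cl2, 0 °C → rt
Reagents that add atoms: none
Why: Buffered Dess–Martin oxidation converts the primary epoxy alcohol into the α,β-epoxy aldehyde without opening either oxirane, and the quaternary C7 cannot epimerise.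

Step 10
Reactants: 13 epoxy aldehyde
Product: 14 secondary alcohol (C8 epimers)
Conditions: MeMgBr, THF, −78 °C; aq. NH4Cl
Reagents that add atoms: methylmagnesium bromide, C[Mg]Br
Why: Grignard addition to the aldehyde is far faster at −78 °C than attack on the hindered secondary ester, and the new C8 carbinol centre is erased in the next step.

Step 11
Reactants: 14 secondary alcohol
Product: 15 epoxy methyl ketone
Conditions: DMP, NaHCO3, CH2Cl2, rt
Reagents that add atoms: none
Why: Dess–Martin oxidation of the secondary alcohol gives a methyl ketone whose only enolisable position is the methyl group, which sets up the aldol.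

Step 12
Reactants: 15 epoxy methyl ketone + 16 methacrolein
Product: 18 aldol adduct (β-hydroxy ketone; C10 epimers), via lithium enolate 17 (not isolated)
Conditions: LiN(SiMe3)2, THF, −78 °C; then 16, −78 °C; AcOH quench
Reagents that add atoms: lithium bis(trimethylsilyl)amide, [Li]N([Si](C)(C)C)[Si](C)(C)C (Li of 17 only)
Why: In this intermolecular aldol addition the amide base deprotonates only the methyl ketone (far more acidic than the ester, and C7 is quaternary) and the lithium enolate adds 1,2 to the non-enolisable enal, joining C9 to C10; the C10 carbinol centre is removed later by elimination.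

Step 13
Reactants: 18 aldol adduct
Product: 19 β-acetoxy ketone
Conditions: Ac2O, pyridine, DMAP (cat.), CH2Cl2, 0 °C
Reagents that add atoms: acetic anhydride, CC(=O)OC(C)=O
Why: Acetylation protects the aldol hydroxyl against the coming oxidation and turns it into the leaving group for the later E1cB step.

Step 14
Reactants: 19 β-acetoxy ketone
Product: 20 C1 alcohol
Conditions: HF·pyridine, pyridine, THF, 0 °C → rt
Reagents that add atoms: none
Why: Buffered fluoride desilylation cleaves the triethylsilyl ether without opening the oxiranes or eliminating the β-acetate.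

Step 15
Reactants: 20 C1 alcohol
Product: 21 ring ketone
Conditions: DMP, NaHCO3, CH2Cl2, rt
Reagents that add atoms: none
Why: Buffered Dess–Martin oxidation gives the ring ketone without epimerising C6 (the trans arrangement is in any case the more stable) or eliminating the β-acetate.

Step 16
Reactants: 21 ring ketone
Product: 22 tertiary triethylsilyl peroxide
Conditions: Co(acac)2 (cat.), O2 (1 atm), Et3SiH, ClCH2CH2Cl, rt
Reagents that add atoms: dioxygen, O=O; triethylsilane, CC[SiH](CC)CC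
Why: In this Isayama–Mukaiyama peroxysilylation a cobalt hydride transfers a hydrogen atom to the terminal CH2 of the only alkene, and the tertiary radical is trapped by O2 and silylated, placing the peroxide regiospecifically on C11 under neutral conditions that leave ketones, esters and oxiranes alone.

Step 17
Reactants: 22 tertiary triethylsilyl peroxide
Product: 23 E-enone silyl peroxide
Conditions: DBU, CH2Cl2, 0 °C
Reagents that add atoms: none
Why: E1cB elimination of acetic acid from the β-acetoxy ketone gives the conjugated enone as the favoured E isomer from both C10 epimers, and the quaternary C11 rules out further isomerisation.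

Step 18
Reactants: 23 E-enone silyl peroxide
Product: 24 target hydroperoxide (CNP0131119.1)
Conditions: HF·pyridine, pyridine, THF, 0 °C
Reagents that add atoms: none
Why: Fluoride-driven desilylation cleaves the labile Si–O bond of the silyl peroxide much faster than anything happens to the oxiranes, ester or enone, releasing the tertiary hydroperoxide with all stereocentres unchanged.

## Compound list

1 | (R)-(−)-carvone, (5R)-2-methyl-5-(prop-1-en-2-yl)cyclohex-2-en-1-one | CC1=CC[C@H](CC1=O)C(C)=C | starting material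
2 | lithium (3R)-6-methyl-3-(prop-1-en-2-yl)cyclohexa-1,5-dien-1-olate (cross-conjugated dienolate of 1) | [Li]OC1=C[C@H](C(C)=C)CC=C1C | intermediate
3 | (5S,6S)-6-hydroxy-2-methyl-5-(prop-1-en-2-yl)cyclohex-2-en-1-one (trans-6-hydroxycarvone) | O[C@@H]1C(=O)C(C)=CC[C@H]1C(C)=C | intermediate
4 | 3-methylbutanoyl chloride | CC(C)CC(=O)Cl | starting material
5 | (1S,6S)-3-methyl-2-oxo-6-(prop-1-en-2-yl)cyclohex-3-en-1-yl 3-methylbutanoate | CC(C)CC(=O)O[C@@H]1C(=O)C(C)=CC[C@H]1C(C)=C | intermediate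
6 | (1S,6S)-6-(3-chloroprop-1-en-2-yl)-3-methyl-2-oxocyclohex-3-en-1-yl 3-methylbutanoate | CC(C)CC(=O)O[C@@H]1C(=O)C(C)=CC[C@H]1C(CCl)=C | intermediate
7 | (1S,2S,6S)-6-(3-chloroprop-1-en-2-yl)-2-hydroxy-3-methylcyclohex-3-en-1-yl 3-methylbutanoate (1β-OH) | CC(C)CC(=O)O[C@@H]1[C@@H](O)C(C)=CC[C@H]1C(CCl)=C | intermediate
8 | (1R,2R,3S,4S,6S)-4-(3-chloroprop-1-en-2-yl)-2-hydroxy-1-methyl-7-oxabicyclo[4.1.0]heptan-3-yl 3-methylbutanoate (1β-OH; 2β,3β-oxirane) | CC(C)CC(=O)O[C@@H]1[C@@H](O)[C@@]2(C)O[C@H]2C[C@H]1C(CCl)=C | intermediate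
9 | (1S,2R,3S,4S,6S)-4-(3-chloroprop-1-en-2-yl)-1-methyl-2-[(triethylsilyl)oxy]-7-oxabicyclo[4.1.0]heptan-3-yl 3-methylbutanoate | CC(C)CC(=O)O[C@@H]1[C@@H](O[Si](CC)(CC)CC)[C@@]2(C)O[C@H]2C[C@H]1C(CCl)=C | intermediate
10 | (1S,2R,3S,4S,6S)-4-[3-(formyloxy)prop-1-en-2-yl]-1-methyl-2-[(triethylsilyl)oxy]-7-oxabicyclo[4.1.0]heptan-3-yl 3-methylbutanoate | CC(C)CC(=O)O[C@@H]1[C@@H](O[Si](CC)(CC)CC)[C@@]2(C)O[C@H]2C[C@H]1C(COC=O)=C | intermediate
11 | (1S,2R,3S,4S,6S)-4-(3-hydroxyprop-1-en-2-yl)-1-methyl-2-[(triethylsilyl)oxy]-7-oxabicyclo[4.1.0]heptan-3-yl 3-methylbutanoate | CC(C)CC(=O)O[C@@H]1[C@@H](O[Si](CC)(CC)CC)[C@@]2(C)O[C@H]2C[C@H]1C(CO)=C | intermediate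
12 | (1S,2R,3S,4R,6S)-4-[(2S)-2-(hydroxymethyl)oxiran-2-yl]-1-methyl-2-[(triethylsilyl)oxy]-7-oxabicyclo[4.1.0]heptan-3-yl 3-methylbutanoate | CC(C)CC(=O)O[C@@H]1[C@@H](O[Si](CC)(CC)CC)[C@@]2(C)O[C@H]2C[C@H]1[C@]1(CO)CO1 | intermediate
13 | (1S,2R,3S,4R,6S)-4-[(2R)-2-formyloxiran-2-yl]-1-methyl-2-[(triethylsilyl)oxy]-7-oxabicyclo[4.1.0]heptan-3-yl 3-methylbutanoate | CC(C)CC(=O)O[C@@H]1[C@@H](O[Si](CC)(CC)CC)[C@@]2(C)O[C@H]2C[C@H]1[C@]1(C=O)CO1 | intermediate
14 | (1S,2R,3S,4R,6S)-4-[(2R)-2-(1-hydroxyethyl)oxiran-2-yl]-1-methyl-2-[(triethylsilyl)oxy]-7-oxabicyclo[4.1.0]heptan-3-yl 3-methylbutanoate (C8 epimers) | CC(C)CC(=O)O[C@@H]1[C@@H](O[Si](CC)(CC)CC)[C@@]2(C)O[C@H]2C[C@H]1[C@]1(C(C)O)CO1 | intermediate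
15 | (1S,2R,3S,4R,6S)-4-[(2R)-2-acetyloxiran-2-yl]-1-methyl-2-[(triethylsilyl)oxy]-7-oxabicyclo[4.1.0]heptan-3-yl 3-methylbutanoate | CC(C)CC(=O)O[C@@H]1[C@@H](O[Si](CC)(CC)CC)[C@@]2(C)O[C@H]2C[C@H]1[C@]1(C(C)=O)CO1 | intermediate
16 | methacrolein (2-methylprop-2-enal) | CC(=C)C=O | starting material
17 | lithium enolate of 15 (C8(OLi)=C9H2) | CC(C)CC(=O)O[C@@H]1[C@@H](O[Si](CC)(CC)CC)[C@@]2(C)O[C@H]2C[C@H]1[C@]1(C(=C)O[Li])CO1 | intermediate
18 | (1S,2R,3S,4R,6S)-4-[(2R)-2-(3-hydroxy-4-methylpent-4-enoyl)oxiran-2-yl]-1-methyl-2-[(triethylsilyl)oxy]-7-oxabicyclo[4.1.0]heptan-3-yl 3-methylbutanoate (C10 epimers) | CC(C)CC(=O)O[C@@H]1[C@@H](O[Si](CC)(CC)CC)[C@@]2(C)O[C@H]2C[C@H]1[C@]1(C(=O)CC(O)C(C)=C)CO1 | intermediate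
19 | (1S,2R,3S,4R,6S)-4-[(2R)-2-(3-acetoxy-4-methylpent-4-enoyl)oxiran-2-yl]-1-methyl-2-[(triethylsilyl)oxy]-7-oxabicyclo[4.1.0]heptan-3-yl 3-methylbutanoate (C10 epimers) | CC(C)CC(=O)O[C@@H]1[C@@H](O[Si](CC)(CC)CC)[C@@]2(C)O[C@H]2C[C@H]1[C@]1(C(=O)CC(OC(C)=O)C(C)=C)CO1 | intermediate
20 | (1R,2R,3S,4R,6S)-4-[(2R)-2-(3-acetoxy-4-methylpent-4-enoyl)oxiran-2-yl]-2-hydroxy-1-methyl-7-oxabicyclo[4.1.0]heptan-3-yl 3-methylbutanoate (C10 epimers) | CC(C)CC(=O)O[C@@H]1[C@@H](O)[C@@]2(C)O[C@H]2C[C@H]1[C@]1(C(=O)CC(OC(C)=O)C(C)=C)CO1 | intermediate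
21 | (1S,3S,4R,6S)-4-[(2R)-2-(3-acetoxy-4-methylpent-4-enoyl)oxiran-2-yl]-1-methyl-2-oxo-7-oxabicyclo[4.1.0]heptan-3-yl 3-methylbutanoate (C10 epimers) | CC(C)CC(=O)O[C@@H]1C(=O)[C@@]2(C)O[C@H]2C[C@H]1[C@]1(C(=O)CC(OC(C)=O)C(C)=C)CO1 | intermediate
22 | (1S,3S,4R,6S)-4-[(2R)-2-{3-acetoxy-4-methyl-4-[(triethylsilyl)peroxy]pentanoyl}oxiran-2-yl]-1-methyl-2-oxo-7-oxabicyclo[4.1.0]heptan-3-yl 3-methylbutanoate (C10 epimers) | CC(C)CC(=O)O[C@@H]1C(=O)[C@@]2(C)O[C@H]2C[C@H]1[C@]1(C(=O)CC(OC(C)=O)C(C)(C)OO[Si](CC)(CC)CC)CO1 | intermediate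
23 | (1S,3S,4R,6S)-1-methyl-4-[(2R)-2-{(2E)-4-methyl-4-[(triethylsilyl)peroxy]pent-2-enoyl}oxiran-2-yl]-2-oxo-7-oxabicyclo[4.1.0]heptan-3-yl 3-methylbutanoate | CC(C)CC(=O)O[C@@H]1C(=O)[C@@]2(C)O[C@H]2C[C@H]1[C@]1(C(=O)/C=C/C(C)(C)OO[Si](CC)(CC)CC)CO1 | intermediate
24 | (1S,3S,4R,6S)-4-{(2R)-2-[(2E)-4-hydroperoxy-4-methylpent-2-enoyl]oxiran-2-yl}-1-methyl-2-oxo-7-oxabicyclo[4.1.0]heptan-3-yl 3-methylbutanoate (CNP0131119.1) | CC(C)CC(=O)O[C@@H]1C(=O)[C@@]2(C)O[C@H]2C[C@H]1[C@]1(C(=O)/C=C/C(C)(C)OO)CO1 | target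

## Summary and fallbacks

Total step count: 18. Longest linear sequence: 18 steps (1 → 24); 4 and 16 are bought.

Steps most likely to fail:

- **Step 8 (Sharpless epoxidation).** The tartrate may be mismatched with the ring stereocentres, or the 2,2-disubstituted epoxy alcohol may be opened on titanium. The fallback sets out from 11 and comes back at 13. Allylic oxidation with MnO2 (CH2Cl2, rt) gives the 2-substituted acrolein F1. F1 is then epoxidised with aqueous H2O2 under iminium catalysis by a diphenylprolinol silyl ether (organocatalytic nucleophilic epoxidation of an α-substituted acrolein). The catalyst enantiomer is the one that gives the (R)-configured C7 of 13, to be confirmed on 2-cyclohexylacrolein. This delivers epoxy aldehyde 13 directly and skips 12.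

- **Step 12 (lithium aldol).** Risks are competing ester enolisation, retro-aldol on work-up, or oxirane damage by the strong base. The fallback sets out from 15 and comes back at 18. Soft enolisation (Me3SiOTf, Et3N, CH2Cl2, −78 °C) gives the trimethylsilyl enol ether F2. A Mukaiyama aldol addition of F2 to 16 (BF3·OEt2, CH2Cl2, −78 °C, short contact, aqueous work-up) then gives 18 without any strong base.

- **Step 16 (cobalt-catalysed peroxysilylation).** The complex substrate may give low conversion, or the alkene may simply be reduced. The fallback sets out from 13 and comes back at 24, replacing hydrogen-atom-transfer peroxidation by a singlet-oxygen ene reaction.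
  - α-Selective carbonyl prenylation of 13 with prenylbarium chloride (prenyl chloride and activated barium from BaI2 and lithium biphenylide, THF, −78 °C) gives the homoallylic alcohol F3.
  - Buffered DMP oxidation gives the β,γ-unsaturated prenyl ketone F4.
  - HF·pyridine removes the silyl ether to give the C1 alcohol F5.
  - DMP oxidation gives the ring ketone F6.
  - Schenck ene reaction of F6 (O2, tetraphenylporphyrin, visible light, CH2Cl2, 0 °C) abstracts a C9 hydrogen, moves the alkene to C9=C10 (E) and places OOH on C11. This gives 24 after chromatographic removal of the regioisomeric secondary hydroperoxide.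

## Further compounds

F1 | step 8 | (1S,2R,3S,4S,6S)-1-methyl-4-(3-oxoprop-1-en-2-yl)-2-[(triethylsilyl)oxy]-7-oxabicyclo[4.1.0]heptan-3-yl 3-methylbutanoate | CC(C)CC(=O)O[C@@H]1[C@@H](O[Si](CC)(CC)CC)[C@@]2(C)O[C@H]2C[C@H]1C(C=O)=C
F2 | step 12 | (1S,2R,3S,4R,6S)-1-methyl-2-[(triethylsilyl)oxy]-4-[(2R)-2-{1-[(trimethylsilyl)oxy]ethenyl}oxiran-2-yl]-7-oxabicyclo[4.1.0]heptan-3-yl 3-methylbutanoate | CC(C)CC(=O)O[C@@H]1[C@@H](O[Si](CC)(CC)CC)[C@@]2(C)O[C@H]2C[C@H]1[C@]1(C(=C)O[Si](C)(C)C)CO1
F3 | step 16 | (1S,2R,3S,4R,6S)-4-[(2R)-2-(1-hydroxy-4-methylpent-3-en-1-yl)oxiran-2-yl]-1-methyl-2-[(triethylsilyl)oxy]-7-oxabicyclo[4.1.0]heptan-3-yl 3-methylbutanoate (C8 epimers) | CC(C)CC(=O)O[C@@H]1[C@@H](O[Si](CC)(CC)CC)[C@@]2(C)O[C@H]2C[C@H]1[C@]1(C(O)CC=C(C)C)CO1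
F4 | step 16 | (1S,2R,3S,4R,6S)-1-methyl-4-[(2R)-2-(4-methylpent-3-enoyl)oxiran-2-yl]-2-[(triethylsilyl)oxy]-7-oxabicyclo[4.1.0]heptan-3-yl 3-methylbutanoate | CC(C)CC(=O)O[C@@H]1[C@@H](O[Si](CC)(CC)CC)[C@@]2(C)O[C@H]2C[C@H]1[C@]1(C(=O)CC=C(C)C)CO1
F5 | step 16 | (1R,2R,3S,4R,6S)-2-hydroxy-1-methyl-4-[(2R)-2-(4-methylpent-3-enoyl)oxiran-2-yl]-7-oxabicyclo[4.1.0]heptan-3-yl 3-methylbutanoate | CC(C)CC(=O)O[C@@H]1[C@@H](O)[C@@]2(C)O[C@H]2C[C@H]1[C@]1(C(=O)CC=C(C)C)CO1
F6 | step 16 | (1S,3S,4R,6S)-1-methyl-4-[(2R)-2-(4-methylpent-3-enoyl)oxiran-2-yl]-2-oxo-7-oxabicyclo[4.1.0]heptan-3-yl 3-methylbutanoate | CC(C)CC(=O)O[C@@H]1C(=O)[C@@]2(C)O[C@H]2C[C@H]1[C@]1(C(=O)CC=C(C)C)CO1
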